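## The problem

The target is a ten-membered carbocycle (C1–C10) whose C9–C10 edge carries a butenolide (O, C12, C11), so that the enol-ester alkene C8=C9 is cross-conjugated with C10=C11 and, through C6=C7, reaches C5. Both ring alkenes, C6=C7 and C8=C9, are ring-cis, which makes a direct end-to-end closure of the medium ring unattractive. The saturated half carries a 1,3,5-array of oxygenated stereocentres: C1 (secondary, methacrylate), C3 (tertiary methyl carbinol) and C5 (secondary allylic, acetate), with C1/C3 and C3/C5 both anti. C3 cannot be made by reduction and C1 is too far from C5 to be controlled by it, so C1 and C3 should come together from the chiral pool; C5 can then be set from C3 by a hydroxyl-directed reduction. The trienyl enol lactone is an acylating agent and a Michael acceptor, the methacrylate does not survive hydride, strong base or peroxide, and the allylic acetate ionises. C13–OH must end free beside two different esters, so all carbanion and hydride chemistry has to be finished before the esters go on, and the four hydroxyls need orthogonal masking. Whenever C5 is a ketone, C3–OH is a β-hydroxy ketone and must be capped against retro-aldol scrambling. The enabling feature is that C5 (oxygenated) and C10 (an alkene carbon bearing C11 and its C13 hydroxymethyl) lie 1,6 across the ring and flank the cis,cis-diene: a C5–C10 bond, an oxygen on C5 and an oxirane on C11/C13 are what an alkoxide-triggered fragmentation consumes, and the temporary six-membered ring A (C5–C10) holds the diene cis.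

## Retrosynthesis

**Ester and protecting-group end.** 36 is cut at the two acyl C–O bonds and at the C5–H bond. The methacrylate (35 from 34), the acetate (33 from 32) and the C5 carbinol (32 from 31) lead back to the ten-membered ketone 30, in which only C3–OH is free. Putting the esters on last keeps them away from amide bases, hydride and peroxide. The forward steps must give an anti-selective directed reduction, secondary-over-tertiary acylations and an oxidative PMB removal that leaves the trienyl lactone alone.

**Ring cut (key).** In 29 (the silyl ether of 30) the C5=O and C10=C11 π bonds and the C13–O–H bond are traded for a C5–C10 σ bond and a C11–O oxirane bond, giving the tricyclic alcohol 27. This is preferred over cutting a ring C–C bond between acyclic halves, because the medium ring is then made by cleavage, not closure, and ring A fixes both alkene geometries. The five-membered enol lactone can span C9/C10 only if C11 lies near the plane of the ring-A diene; that forces the C10–C1 bond axial and the C5–C4 bond equatorial on ring A. Rings A and B are therefore cis-fused, with the C5 oxygen gauche to C11, and a trans-fused isomer would have to twist the diene, so 27 is targeted as the cis isomer. 27 has five stereocentres but only C1 and C3 survive; the forward step must cleave C5–C10 faster than any other alkoxide-triggered process.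

**Lactone, C13 and oxirane.** 27 is simplified by removing the oxirane oxygen (from 25), the enol-ester C12–O bond (from acid 24) and C13 (from aldehyde 22). C13 is introduced on the aldehyde by amine catalysis and not on the enol lactone, whose enolate could expel the dienolate as a ketene. The oxirane is made last, on the rigid lactone, so that its configuration is set by the C5 substituent. C5–O must be silylated from its creation until step 21, because the free cis-hydroxy acid would close the saturated C5–O lactone instead.

**Ring A.** 21 is opened at C5–C6 to the diketone 19, whose 3-methylbut-3-enoyl group is the C9–C6 unit. The C8 methylene between the ketone and the alkene is the most acidic site, so the dienolate forms regiospecifically and can only close through C6. The alternative of adding C6 to the C5 ketone intermolecularly and closing by metathesis would place C6 equatorial and give the useless trans fusion. The allyl group on C10 is the masked C11–C12 unit (22 from 21); an ester there would lactonise with the C9 alkoxide of 16.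

**Quaternary C10.** 19 goes back through 16 (C9–C8 bond, Grignard addition) to the aldehyde 14, and 14 to the ketone 9 by a Wittig–Claisen sequence that forms both C10–C9 and C10–C11 from one carbonyl. Enolate alkylation of a C5 ketone was rejected because every C10 carbanion has the C1 ether as a β-leaving group. The [3,3] shift must deliver C11 to the face anti to the axial C5 silyl ether.

**Ring B from the chiral pool.** 9 is the C10 ketone of a cyclohexane that maps onto (−)-quinic acid 1: its C5 and C1 are C1 and C3 of the target in the right absolute sense, the carboxyl becomes the C3 methyl (2 to 5), and the cis-3,4-diol supplies C5–O and the C10 ketone (6 to 9).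

## Roads not taken

**Alternative 1:** The cut is C1–C2 of the carbocycle, made forward by a [2,3]-Wittig shift. A carbanion at C1, extended through the butenolide, would attack across an O–C14 allylic ether, form C1–C2, break O–C14 and contract an eleven-membered oxacycle to the C1 carbinol A1, which has an exocyclic C3 methylene. Its merits are real: the ring is made by contraction of an easier macro-ether, the C1 carbinol appears in the same step, and the butenolide is already complete, which is more convergent than the linear sequence chosen here. Its weak points are the carbanion, which is a vinylogous lactone enolate with α/γ ambiguity and a competing [1,2] shift, and C1, which would have to be set by transannular control from C5. C3 would still have to be made by hydrating a methylene group in a flexible ten-membered ring. The chosen plan is longer but takes C1 and C3 from quinic acid and leaves only C5 to be controlled.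

**Alternative 2:** The cut is C11–C12 and C12–O. Forward, Pd(PPh3)4-catalysed carbonylation at a C11–iodine bond would insert CO as C12, and the C9 dienolate oxygen would capture the acylpalladium to give A2 with the butenolide and the C8=C9 alkene. This is the gentlest way to make the sensitive ylidene butenolide, under nearly neutral conditions and at the very end, and in that respect it is better than carrying an enol lactone through five steps. It leaves the main problem unsolved: the ten-membered ring with a Z trisubstituted alkene, a stereodefined tetrasubstituted iodoalkene and three stereocentres must already exist. The chosen plan makes ring and butenolide together and has only the strain-releasing fragmentation to set against the milder lactone formation.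

**Alternative 3:** The cut is C1–C10, with C3–C8 reconnected. Forward, a potassium alkoxide on a six-membered ring bearing two cis alkenyl groups would undergo an anionic oxy-Cope shift, expanding the ring by four atoms to the cyclodecadienone A3, with C8=C9 and a silyl ketene acetal in place of the lactone. It shares the logic of the chosen plan (medium ring by rearrangement of a six-membered ring), rests on a very well-tested reaction and creates C1 by chirality transfer; in step count it is probably equal or shorter. Against it, C3 emerges as a ketone and the methyl carbinol must then be set by addition inside the ten-membered ring, C10 emerges sp3 and the ketene acetal must be oxidised to the butenolide, and an electron-rich furan is asked to act as one of the alkenes. The chosen plan has the secure C3 centre and the correct oxidation level at C10–C11 to set against this.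

Key step: step 22

Remark on numbering: target locants are used throughout (C1 methacrylate carbinol, C3 methyl carbinol, C5 acetate carbinol, C6=C7(CH3), C8=C9(O), C10=C11(C13H2OH), C12 lactone carbonyl); quinic acid C5, C6, C1, C2, C3 and C4 become C1, C2, C3, C4, C5 and C10.

Assumption: allyl chloromethyl ether (11) is bought; the E/Z mixture 13 and the C9 epimers of 16 and 17 are used as mixtures because these elements are erased in steps 10 and 13.

## Route

Step 1
Reactants: 1 (−)-quinic acid
Product: 2 3,4-O-isopropylidene-1,5-quinide (γ-lactone acetonide of 1)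
Conditions: Me2C(OMe)2, TsOH·H2O (cat.), acetone, reflux
Reagents that add atoms: 2,2-dimethoxypropane, COC(C)(C)OC
Why: Acid-catalysed lactonisation of the carboxyl onto the cis 5-OH and acetal formation on the cis 3,4-diol; no stereocentre is touched and only the tertiary 1-OH stays free.

Step 2
Reactants: 2 3,4-O-isopropylidene-1,5-quinide
Product: 3 triol acetonide (1-hydroxymethyl, 1-OH and 5-OH free)
Conditions: LiAlH4, THF, 0 °C to rt
Reagents that add atoms: none
Why: Hydride reduction of a lactone to the diol; the acetal is inert.

Step 3
Reactants: 3 triol acetonide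
Product: 4 primary mono-tosylate of 3
Conditions: TsCl (1.1 equiv), pyridine, 0 °C
Reagents that add atoms: 4-toluenesulfonyl chloride, Cc1ccc(cc1)S(Cl)(=O)=O
Why: Selective sulfonylation of the primary hydroxyl in the presence of a secondary and a tertiary one.

Step 4
Reactants: 4 primary mono-tosylate
Product: 5 methyl carbinol acetonide (C1–OH secondary, C3(OH)CH3, acetonide on the C5 and C10 oxygens)
Conditions: LiAlH4, THF, reflux
Reagents that add atoms: none
Why: Hydride displacement of the primary sulfonate, assisted by the neighbouring tertiary alkoxide, turns the former carboxyl carbon into the C3 methyl group; the C3 configuration is not involved.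

Step 5
Reactants: 5 methyl carbinol acetonide
Product: 6 C1 4-methoxybenzyl ether of 5
Conditions: NaH (1.1 equiv), PMBCl, Bu4NI (cat.), DMF, 0 °C
Reagents that add atoms: 4-methoxybenzyl chloride, COc1ccc(CCl)cc1
Why: Williamson etherification; the secondary alkoxide is alkylated much faster than the tertiary C3 alkoxide.

Step 6
Reactants: 6 C1 4-methoxybenzyl ether
Product: 7 triol (C3–OH, C5–OH, C10–OH; C1–OPMB)
Conditions: AcOH/H2O 4:1, 45 °C
Reagents that add atoms: none
Why: Acid hydrolysis of a cis-fused cyclohexane acetonide; the PMB ether survives aqueous acetic acid.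

Step 7
Reactants: 7 triol
Product: 8 C5 tert-butyldimethylsilyl ether of 7
Conditions: TBSCl (1.1 equiv), imidazole, DMF, 0 °C
Reagents that add atoms: tert-butyldimethylsilyl chloride, CC(C)(C)[Si](C)(C)Cl
Why: Silylation of the more accessible secondary hydroxyl; the C10 hydroxyl is flanked by two oxygenated carbons and the C3 hydroxyl is tertiary, as in the known selective silylation of quinate triols.

Step 8
Reactants: 8 C5 silyl ether
Product: 9 C10 ketone (C1–OPMB, C5–OTBS, C3–OH)
Conditions: Dess–Martin periodinane, NaHCO3, CH2Cl2, rt
Reagents that add atoms: none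
Why: Dess–Martin oxidation of the only secondary alcohol under buffered, non-epimerising conditions; the ketone has no β-leaving group.

Step 9
Reactants: 10 triphenylphosphine; 11 allyl chloromethyl ether
Product: 12 (allyloxymethyl)triphenylphosphonium chloride
Conditions: PhMe, 60 °C
Reagents that add atoms: none
Why: SN2 quaternisation of the phosphine by an α-chloro ether.

Step 10
Reactants: 9 C10 ketone; 12 (allyloxymethyl)triphenylphosphonium chloride
Product: 14 quaternary aldehyde (C10 carries formyl = C9, trans to C1–OPMB, and allyl = C11/C12 plus one carbon, cis to C1–OPMB), via allyl enol ether 13 (not isolated)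
Conditions: 12 (2.5 equiv), KOt-Bu, THF, 0 °C, then 9, 0 °C to rt; solvent switch to xylene, 140 °C
Reagents that add atoms: none
Why: Wittig olefination to the allyl enol ether followed by thermal Claisen rearrangement, a known way from ketones to α-allyl quaternary aldehydes. In the chair with C1–OPMB and C3–CH3 equatorial the C5 silyl ether is axial and blocks its own face, so the new C10–C bond forms axially on the opposite face, cis to C1–OPMB.

Step 11
Reactants: 14 quaternary aldehyde; 15 2-methylallylmagnesium chloride
Product: 16 homoallylic alcohol (C9 epimers; C10–CH(OH)–CH2–C(CH3)=CH2)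
Conditions: 15 (3 equiv), THF, −78 to 0 °C
Reagents that add atoms: none
Why: Grignard addition to a non-enolisable aldehyde; the symmetric allyl reagent has no regiochemical issue, and no ester is present that the C9 alkoxide could attack.

Step 12
Reactants: 16 homoallylic alcohol
Product: 17 triol (C9–OH, C5–OH, C3–OH)
Conditions: Bu4NF, THF, rt
Reagents that add atoms: none
Why: Fluoride cleavage of the secondary silyl ether.

Step 13
Reactants: 17 triol
Product: 18 diketone (C5 ketone; C10 bears 3-methylbut-3-enoyl and allyl; C3–OH)
Conditions: Dess–Martin periodinane (3 equiv), NaHCO3, CH2Cl2, 0 °C to rt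
Reagents that add atoms: none
Why: Dess–Martin oxidation of both secondary alcohols in one operation; C10 is quaternary, so the 1,3-diketone cannot enolise between the carbonyls, and the buffer keeps the β,γ-alkene out of conjugation.

Step 14
Reactants: 18 diketone
Product: 19 C3 tert-butyldimethylsilyl ether of 18
Conditions: TBSOTf, 2,6-lutidine, CH2Cl2, −78 to 0 °C
Reagents that add atoms: tert-butyldimethylsilyl triflate, CC(C)(C)[Si](C)(C)OS(=O)(=O)C(F)(F)F
Why: Silyl triflate silylation of a tertiary alcohol; it is done now because C5 is trigonal and offers no syn-axial partner, and it blocks retro-aldol cleavage of the C3 carbinol in all later basic steps.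

Step 15
Reactants: 19 C3 silyl ether diketone
Product: 21 cis-fused bicyclic enone (ring A: C5(OSiEt3)–C6H2–C7(CH3)=C8H–C9(=O)–C10; C5–O cis to the C10 allyl group), via lithium aldolate 20 (not isolated)
Conditions: LiN(SiMe3)2 (1.1 equiv), THF, −78 to −30 °C; then TESOTf, −78 °C
Reagents that add atoms: triethylsilyl triflate, CC[Si](CC)(CC)OS(=O)(=O)C(F)(F)F
Why: Intramolecular vinylogous aldol addition: the C8 methylene, flanked by ketone and alkene, is deprotonated selectively and the dienolate can reach C5 only through C6. The aldol is reversible, and only the cis-fused aldolate has an equatorial, unhindered oxygen, whereas the trans aldolate oxygen is axial and syn to the C3 silyl ether; silyl triflate therefore traps the cis isomer, which sets C5.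

Step 16
Reactants: 21 cis-fused bicyclic enone
Product: 22 aldehyde (C10–CH2–CHO; C11 and C12)
Conditions: OsO4 (cat.), NaIO4, 2,6-lutidine, dioxane/H2O, rt
Reagents that add atoms: osmium tetroxide (oxygen carrier), O=[Os](=O)(=O)=O; sodium periodate, [Na+].[O-]I(=O)(=O)=O
Why: Lemieux–Johnson cleavage of the terminal allyl alkene; the trisubstituted enone alkene is electron-poor and is left.

Step 17
Reactants: 22 aldehyde
Product: 23 α-methylene aldehyde (C10–C(=CH2)–CHO; C13 installed)
Conditions: 37% aq. CH2O, pyrrolidine (cat.), EtCO2H (cat.), i-PrOH, 45 °C
Reagents that add atoms: formaldehyde, C=O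
Why: Amine-catalysed Mannich condensation and elimination (α-methylenation of an aldehyde) without strong base; the aldehyde forms its enamine far faster than the hindered enone.

Step 18
Reactants: 23 α-methylene aldehyde
Product: 24 α-substituted acrylic acid (C10–C(=CH2)–CO2H)
Conditions: NaClO2, NaH2PO4, 2-methylbut-2-ene, t-BuOH/H2O, 0 °C to rt
Reagents that add atoms: sodium chlorite, [Na+].[O-]Cl=O
Why: Pinnick oxidation, which tolerates enals, enones, silyl ethers and PMB ethers.

Step 19
Reactants: 24 α-substituted acrylic acid
Product: 25 tricyclic α-methylene dienol lactone (C9–O–C12 lactone; C6=C7 and C8=C9 in ring A)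
Conditions: 2,4,6-Cl3C6H2COCl, Et3N, PhMe, rt; then DMAP, 60 °C
Reagents that add atoms: none
Why: Enol lactonisation of a γ-keto acid through a mixed anhydride: the C9 carbonyl oxygen is acylated through a five-membered transition state and base removes the γ-hydrogen at C6, giving the dienol ester. The cis fusion is what lets C11 lie in the diene plane, and the silylated C5 oxygen cannot compete for the acyl group.

Step 20
Reactants: 25 tricyclic α-methylene dienol lactone
Product: 26 spiro-epoxy dienol lactone (oxirane on C11/C13, oxygen on the lactone face towards C1)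
Conditions: t-BuOOH (anhydrous), DBU, CH2Cl2, 0 °C
Reagents that add atoms: tert-butyl hydroperoxide, CC(C)(C)OO
Why: Nucleophilic (Weitz–Scheffer type) epoxidation of an α-methylene lactone, which spares the electron-rich diene. The peroxide adds to C13 and the C11–O bond closes on the face away from the C5 silyloxy group, which sets C11.

Step 21
Reactants: 26 spiro-epoxy dienol lactone
Product: 27 fragmentation precursor (26 with free C5–OH; C3–OTBS, C1–OPMB)
Conditions: HF·pyridine, pyridine, THF, 0 °C
Reagents that add atoms: none
Why: Buffered acidic fluoride removes the triethylsilyl group far faster than the tertiary tert-butyldimethylsilyl group; the alkoxide is deliberately not generated in this step.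

Step 22
Reactants: 27 fragmentation precursor
Product: 29 ten-membered C5 ketone with the complete hydroxymethyl ylidene butenolide (C3–OTBS, C1–OPMB), via potassium C5 alkoxide 28 (not isolated)
Conditions: KN(SiMe3)2 (1.05 equiv), THF, −78 to −20 °C; aq. NH4Cl at −78 °C
Reagents that add atoms: none
Why: The base deprotonates the only acidic site, C5–OH. The alkoxide pushes into the C5–C10 bond, which is the sp3–sp3 bond of a cyclohexa-1,3-diene and lies β to the oxirane, so C5=O and C10=C11 form while the C11–O oxirane bond breaks and the oxygen stays on C13. The closest known reaction type is the Grob fragmentation of epoxy alkoxides used to open fused bicycles to medium rings; if the roughly 130° alignment is too poor for a synchronous path, the alkoxide opens ring A to the C5 trienolate, whose C10 terminus expels the oxirane oxygen, and both paths give 29. The ten-membered ring is not closed end to end: it appears when the bond shared by rings A and B is cut, and the strain of the cis-fused tricycle (C6 axial on ring B, syn to the C3 silyl ether) is released. No stereocentre is created; C5, C10 and C11 become trigonal, C1 and C3 are untouched, and the cis geometry of C6=C7 and C8=C9 is inherited from ring A, with the lactone holding C12 cis to C9. The step needs C5–C10 cleavage to outrun acyl transfer, retro-aldol cleavage and elimination: O5 is gauche to C11 but cannot reach C12, because the tetrahedral intermediate would twist C8=C9 out of ring A; C10 is quaternary; the C3 oxygen is silylated; and the oxirane oxygen sits on the lactone face away from C5. The cold quench protonates the C13 alkoxide before it can enolise C4.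

Step 23
Reactants: 29 ten-membered C5 ketone
Product: 30 β-hydroxy ketone (C3–OH and C13–OH free)
Conditions: HF·pyridine, THF, rt
Reagents that add atoms: none
Why: Acidic fluoride cleavage of the tertiary silyl ether; acidic conditions avoid retro-aldol opening of the ring and leave the enol lactone intact.

Step 24
Reactants: 30 β-hydroxy ketone
Product: 31 C13 tert-butyldimethylsilyl ether of 30
Conditions: TBSCl, imidazole, CH2Cl2, 0 °C
Reagents that add atoms: tert-butyldimethylsilyl chloride, CC(C)(C)[Si](C)(C)Cl
Why: Silylation of the primary allylic alcohol; the tertiary C3–OH does not react with the silyl chloride.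

Step 25
Reactants: 31 C13 silyl ether
Product: 32 anti-1,3-diol (C5 S, C5–OH anti to C3–OH)
Conditions: Me4NBH(OAc)3, AcOH/MeCN, −30 °C
Reagents that add atoms: none
Why: Evans–Saksena hydroxyl-directed reduction: the C3 alkoxy(diacetoxy)borohydride delivers hydride intramolecularly through a chair transition state, giving the 1,3-anti diol; the reagent does not reduce the lactone or add in a conjugate sense.

Step 26
Reactants: 32 anti-1,3-diol
Product: 33 C5 acetate
Conditions: Ac2O, pyridine, DMAP (cat.), CH2Cl2, 0 °C
Reagents that add atoms: acetic anhydride, CC(=O)OC(C)=O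
Why: Acylation of the secondary allylic alcohol; the tertiary C3–OH is left.

Step 27
Reactants: 33 C5 acetate
Product: 34 C1 alcohol
Conditions: DDQ, CH2Cl2/pH 7 buffer, 0 °C
Reagents that add atoms: none
Why: Oxidative cleavage of the 4-methoxybenzyl ether; the resulting allylic alcohol is attached to an electron-poor butenolide and is not oxidised further.

Step 28
Reactants: 34 C1 alcohol
Product: 35 C1 methacrylate (C13–OTBS)
Conditions: methacryloyl chloride, Et3N, DMAP (cat.), CH2Cl2, 0 °C
Reagents that add atoms: methacryloyl chloride, C=C(C)C(Cl)=O
Why: Esterification of the only secondary hydroxyl; the tertiary C3–OH is inert under these conditions.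

Step 29
Reactants: 35 C1 methacrylate
Product: 36 CNP0246543.1 (target)
Conditions: HF·pyridine, pyridine, THF, 0 °C to rt
Reagents that add atoms: none
Why: Acidic fluoride desilylation of the primary allylic silyl ether; no base is present that could cause acyl migration or attack the esters.

## Compound list

1 | (−)-quinic acid | OC(=O)[C@]1(O)C[C@@H](O)[C@@H](O)[C@H](O)C1 | starting material
2 | 3,4-O-isopropylidene-1,5-quinide (carboxyl lactonised onto O5, O3/O4 as acetonide, tertiary 1-OH free) | O=C1O[C@@H]2C[C@@]1(O)C[C@H]3OC(C)(C)O[C@H]32 | intermediate
3 | lactone-reduced triol acetonide (1-hydroxymethyl, 1-OH, 5-OH) | O[C@@H]1C[C@@](CO)(O)C[C@H]2OC(C)(C)O[C@H]21 | intermediate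
4 | primary mono-tosylate of 3 | O[C@@H]1C[C@@](COS(=O)(=O)c3ccc(C)cc3)(O)C[C@H]2OC(C)(C)O[C@H]21 | intermediate
5 | methyl carbinol acetonide (C1–OH cis to C3–CH3 and trans to C3–OH; acetonide oxygens on C5 and C10, cis to C3–OH) | O[C@@H]1C[C@@](C)(O)C[C@H]2OC(C)(C)O[C@H]21 | intermediate
6 | C1 4-methoxybenzyl ether of 5 | COc1ccc(CO[C@@H]2C[C@@](C)(O)C[C@H]3OC(C)(C)O[C@H]32)cc1 | intermediate
7 | triol (C3–OH, C5–OH and C10–OH all on the ring face opposite to C1–OPMB) | COc1ccc(CO[C@@H]2C[C@@](C)(O)C[C@@H](O)[C@H]2O)cc1 | intermediate
8 | C5 tert-butyldimethylsilyl ether of 7 | COc1ccc(CO[C@@H]2C[C@@](C)(O)C[C@@H](O[Si](C)(C)C(C)(C)C)[C@H]2O)cc1 | intermediate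
9 | C10 ketone (C1–OPMB, C5–OTBS, C3–OH) | COc1ccc(CO[C@@H]2C[C@@](C)(O)C[C@@H](O[Si](C)(C)C(C)(C)C)C2=O)cc1 | intermediate
10 | triphenylphosphine | c1ccc(cc1)P(c1ccccc1)c1ccccc1 | starting material
11 | allyl chloromethyl ether | C=CCOCCl | starting material
12 | (allyloxymethyl)triphenylphosphonium chloride | C=CCOC[P+](c1ccccc1)(c1ccccc1)c1ccccc1.[Cl-] | intermediate
13 | C10 (allyloxy)methylidene enol ether of 9 (E/Z mixture, not isolated) | COc1ccc(CO[C@@H]2C[C@@](C)(O)C[C@@H](O[Si](C)(C)C(C)(C)C)C2=COCC=C)cc1 | intermediate
14 | quaternary aldehyde (C10: formyl trans to C1–OPMB and cis to C5–OTBS; allyl cis to C1–OPMB) | COc1ccc(CO[C@@H]2C[C@@](C)(O)C[C@@H](O[Si](C)(C)C(C)(C)C)[C@]2(C=O)CC=C)cc1 | intermediate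
15 | 2-methylallylmagnesium chloride | CC(=C)C[Mg]Cl | starting material
16 | homoallylic alcohol (C9 epimers) | COc1ccc(CO[C@@H]2C[C@@](C)(O)C[C@@H](O[Si](C)(C)C(C)(C)C)[C@]2(C(O)CC(C)=C)CC=C)cc1 | intermediate
17 | triol (C9–OH epimers, C5–OH, C3–OH) | COc1ccc(CO[C@@H]2C[C@@](C)(O)C[C@@H](O)[C@]2(C(O)CC(C)=C)CC=C)cc1 | intermediate
18 | diketone (C5 ketone; C10 with 3-methylbut-3-enoyl and allyl) | COc1ccc(CO[C@@H]2C[C@@](C)(O)CC(=O)[C@]2(C(=O)CC(C)=C)CC=C)cc1 | intermediate
19 | C3 tert-butyldimethylsilyl ether of 18 | COc1ccc(CO[C@@H]2C[C@@](C)(O[Si](C)(C)C(C)(C)C)CC(=O)[C@]2(C(=O)CC(C)=C)CC=C)cc1 | intermediate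
20 | lithium aldolate, cis-fused (not isolated) | COc1ccc(CO[C@@H]2C[C@@](C)(O[Si](C)(C)C(C)(C)C)C[C@@]3([O-])CC(C)=CC(=O)[C@]32CC=C)cc1.[Li+] | intermediate
21 | cis-fused bicyclic enone (C5–OSiEt3 cis to the C10 allyl group and trans to C3–OTBS; C6 and C9 on the same face of ring B) | COc1ccc(CO[C@@H]2C[C@@](C)(O[Si](C)(C)C(C)(C)C)C[C@@]3(O[Si](CC)(CC)CC)CC(C)=CC(=O)[C@]32CC=C)cc1 | intermediate
22 | aldehyde (C10–CH2–CHO) | COc1ccc(CO[C@@H]2C[C@@](C)(O[Si](C)(C)C(C)(C)C)C[C@@]3(O[Si](CC)(CC)CC)CC(C)=CC(=O)[C@]32CC=O)cc1 | intermediate
23 | α-methylene aldehyde (C10–C(=CH2)–CHO) | COc1ccc(CO[C@@H]2C[C@@](C)(O[Si](C)(C)C(C)(C)C)C[C@@]3(O[Si](CC)(CC)CC)CC(C)=CC(=O)[C@]32C(=C)C=O)cc1 | intermediate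
24 | α-substituted acrylic acid (C10–C(=CH2)–CO2H) | COc1ccc(CO[C@@H]2C[C@@](C)(O[Si](C)(C)C(C)(C)C)C[C@@]3(O[Si](CC)(CC)CC)CC(C)=CC(=O)[C@]32C(=C)C(=O)O)cc1 | intermediate
25 | tricyclic α-methylene dienol lactone (rings A and B cis-fused) | COc1ccc(CO[C@@H]2C[C@@](C)(O[Si](C)(C)C(C)(C)C)C[C@@]3(O[Si](CC)(CC)CC)C=C(C)C=C4OC(=O)C(=C)[C@]423)cc1 | intermediate
26 | spiro-epoxy dienol lactone (oxirane oxygen on the lactone face towards C1) | COc1ccc(CO[C@@H]2C[C@@](C)(O[Si](C)(C)C(C)(C)C)C[C@@]3(O[Si](CC)(CC)CC)C=C(C)C=C4OC(=O)[C@]5(CO5)[C@]423)cc1 | intermediate
27 | fragmentation precursor: cis-fused tricyclic spiro-epoxy dienol lactone with free C5–OH (C3–OTBS, C1–OPMB) | COc1ccc(CO[C@@H]2C[C@@](C)(O[Si](C)(C)C(C)(C)C)C[C@@]3(O)C=C(C)C=C4OC(=O)[C@]5(CO5)[C@]423)cc1 | intermediate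
28 | potassium C5 alkoxide of 27 (not isolated) | COc1ccc(CO[C@@H]2C[C@@](C)(O[Si](C)(C)C(C)(C)C)C[C@@]3([O-])C=C(C)C=C4OC(=O)[C@]5(CO5)[C@]423)cc1.[K+] | intermediate
29 | ten-membered C5 ketone with hydroxymethyl ylidene butenolide (C3–OTBS, C1–OPMB; C6=C7 and C8=C9 ring-cis) | COc1ccc(CO[C@@H]2C[C@@](C)(O[Si](C)(C)C(C)(C)C)CC(=O)/C=C(C)\C=C3\OC(=O)C(CO)=C32)cc1 | intermediate
30 | β-hydroxy ketone (C3–OH, C13–OH free) | COc1ccc(CO[C@@H]2C[C@@](C)(O)CC(=O)/C=C(C)\C=C3\OC(=O)C(CO)=C32)cc1 | intermediate
31 | C13 tert-butyldimethylsilyl ether of 30 | COc1ccc(CO[C@@H]2C[C@@](C)(O)CC(=O)/C=C(C)\C=C3\OC(=O)C(CO[Si](C)(C)C(C)(C)C)=C32)cc1 | intermediate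
32 | anti-1,3-diol (C5 S) | COc1ccc(CO[C@@H]2C[C@@](C)(O)C[C@H](O)/C=C(C)\C=C3\OC(=O)C(CO[Si](C)(C)C(C)(C)C)=C32)cc1 | intermediate
33 | C5 acetate | COc1ccc(CO[C@@H]2C[C@@](C)(O)C[C@H](OC(C)=O)/C=C(C)\C=C3\OC(=O)C(CO[Si](C)(C)C(C)(C)C)=C32)cc1 | intermediate
34 | C1 alcohol | O[C@@H]1C[C@@](C)(O)C[C@H](OC(C)=O)/C=C(C)\C=C2\OC(=O)C(CO[Si](C)(C)C(C)(C)C)=C21 | intermediate
35 | C1 methacrylate, C13 silyl ether | C=C(C)C(=O)O[C@@H]1C[C@@](C)(O)C[C@H](OC(C)=O)/C=C(C)\C=C2\OC(=O)C(CO[Si](C)(C)C(C)(C)C)=C21 | intermediate
36 | CNP0246543.1 (C1 R, C3 S, C5 S in the numbering used here) | C=C(C)C(=O)O[C@@H]1C[C@@](C)(O)C[C@H](OC(C)=O)/C=C(C)\C=C2\OC(=O)C(CO)=C21 | target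

## Step count and least certain steps

Total step count: 29. Longest linear sequence: 28 (steps 1–8 and 10–29); step 9 is a side step.

**Step 22 (key).** The breaking C5–C10 bond and the oxirane C–O bond are not anti-periplanar. Cleavage may therefore be slow enough for the base to degrade the enol lactone, or for the ring-opened carbanion to lose the C1 ether by β-elimination instead of opening the oxirane. Fallback: the same bonds are broken homolytically. Starting from 27, PhI(OAc)2 and I2 under visible light in CH2Cl2 at 0 °C generate the C5 hypoiodite and alkoxyl radical. β-Scission of C5–C10 gives the C10 radical, the adjacent oxirane opens to the C13 alkoxyl radical, and thiosulfate work-up returns the alcohol, rejoining the route at 29. An oxygen radical cannot take part in acyl transfer or elimination. No new isolated compound is involved.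

**Step 10.** The basic alkoxymethylene ylide may enolise the hindered, doubly α-oxygenated ketone and scramble C1 or C5, and the sigmatropic shift may show poor facial selectivity. Fallback from 9: sulfur-ylide epoxidation (Me3SI, KOt-Bu, DMSO/THF) gives the spiro-epoxide F1. Meinwald rearrangement with MgBr2·OEt2 gives the α-branched aldehyde F2. α-Allylation of its pyrrolidine enamine with allyl acetate and Pd(PPh3)4 (enamine plus π-allylpalladium catalysis) installs the allyl group on the same axial face and returns to 14.

**Step 15.** The trans-fused aldolate may be silylated instead of the cis one, or the base may enolise C4 with loss of the C3 silanolate.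

**Step 19.** O-acylation of the cross-conjugated enone may fail, with intermolecular anhydride formation or ionisation at C5 taking over. Fallback from 24: the acid is converted with C6F5OH and EDC into the pentafluorophenyl ester F3. KN(SiMe3)2 at −78 °C then forms the C9 dienolate, which is O-acylated intramolecularly (enolate acylation instead of carbonyl activation) to give 25.

**Step 20.** The peroxide anion may attack the enol-lactone carbonyl and open the ring instead of adding to C13. Fallback from 23: the oxirane is made before the lactone. t-BuOOH/DBU epoxidises the enal to the epoxy aldehyde F4 (C11 epimers), Pinnick oxidation gives the glycidic acid F5, and the step 19 lactonisation conditions give 26 together with its C11 epimer F6. F6 is carried forward as well, because the stepwise fragmentation path does not depend on the oxirane configuration.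

**Step 25.** The conformation of the ten-membered ring may override the chelate and deliver hydride to the wrong face. Fallback from 31: the epimeric alcohol F7, if it is the product, is inverted by a Mitsunobu reaction with acetic acid (PPh3, DIAD, PhMe, 0 °C), which gives the acetate 33 directly.

## Further compounds

F0 | step 22 | none | none
F1 | step 10 | C10 spiro-epoxide of 9 (C10 epimers) | COc1ccc(CO[C@@H]2C[C@@](C)(O)C[C@@H](O[Si](C)(C)C(C)(C)C)C23CO3)cc1
F2 | step 10 | C10 formyl compound (C10–H, C10 epimers) | COc1ccc(CO[C@@H]2C[C@@](C)(O)C[C@@H](O[Si](C)(C)C(C)(C)C)C2C=O)cc1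
F3 | step 19 | pentafluorophenyl ester of 24 | COc1ccc(CO[C@@H]2C[C@@](C)(O[Si](C)(C)C(C)(C)C)C[C@@]3(O[Si](CC)(CC)CC)CC(C)=CC(=O)[C@]32C(=C)C(=O)Oc4c(F)c(F)c(F)c(F)c4F)cc1
F4 | step 20 | epoxy aldehyde (C11 epimers) | COc1ccc(CO[C@@H]2C[C@@](C)(O[Si](C)(C)C(C)(C)C)C[C@@]3(O[Si](CC)(CC)CC)CC(C)=CC(=O)[C@]32C4(C=O)CO4)cc1
F5 | step 20 | glycidic acid (C11 epimers) | COc1ccc(CO[C@@H]2C[C@@](C)(O[Si](C)(C)C(C)(C)C)C[C@@]3(O[Si](CC)(CC)CC)CC(C)=CC(=O)[C@]32C4(C(=O)O)CO4)cc1
F6 | step 20 | C11 epimer of 26 | COc1ccc(CO[C@@H]2C[C@@](C)(O[Si](C)(C)C(C)(C)C)C[C@@]3(O[Si](CC)(CC)CC)C=C(C)C=C4OC(=O)[C@@]5(CO5)[C@]423)cc1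
F7 | step 25 | C5 epimer of 32 (syn-1,3-diol) | COc1ccc(CO[C@@H]2C[C@@](C)(O)C[C@@H](O)/C=C(C)\C=C3\OC(=O)C(CO[Si](C)(C)C(C)(C)C)=C32)cc1
A1 | alternative 1 | ten-membered C1 carbinol with exocyclic C3 methylene | O[C@@H]1CC(=C)C[C@H](O[Si](CC)(CC)CC)/C=C(C)\C=C2\OC(=O)C(CO[Si](C)(C)C(C)(C)C)=C21
A2 | alternative 2 | protected target skeleton with the complete ylidene butenolide | COc1ccc(CO[C@@H]2C[C@@](C)(O)C[C@H](O[Si](CC)(CC)CC)/C=C(C)\C=C3\OC(=O)C(CO[Si](C)(C)C(C)(C)C)=C32)cc1
A3 | alternative 3 | cyclodecadienone (C3 ketone) with the ylidene silyl ketene acetal | COc1ccc(CO[C@@H]2CC(=O)C[C@H](O[Si](CC)(CC)CC)/C=C(C)\C=C3\OC(O[Si](C(C)C)(C(C)C)C(C)C)=C(CO[Si](C)(C)C(C)(C)C)[C@H]32)cc1
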